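The route rests on cutting the lower pyran ring at O1–C8a and C2–C3. In the key step a Z-γ-alkoxyallylborane, generated from the 2-aryl allyl ether 22 that already carries the complete upper flavan, adds to 3,4-bis(benzyloxy)benzaldehyde and sets C2 and C3 (syn, 2,3-cis) under isopinocampheyl control. The alkoxide formed then displaces the fluoride on ring A carbon C8a, ortho to C4a, and closes the ring in the same flask. The step exploits the syn C2–O1/C3–O pattern next to an aromatic C8a–O bond. The 4-methylene group left at C4 is cleaved to the ketone and reduced last. The upper unit is made by the same annulation and joined by aryllithium addition and ionic hydrogenation (all-cis).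

Key step: step 13

Remark: the isopinocampheyl groups derived from (+)-α-pinene are taken to direct the allyl unit to the aldehyde face that gives 2R, as in their additions to other aromatic aldehydes; the antipodal borane would be used otherwise. Compounds 1, 3, 7 and 12 are taken as catalogue compounds.

Step 1
Reactants: 1 3-fluorocatechol
Product: 2 1,2-bis(benzyloxy)-3-fluorobenzene
Conditions: BnBr, K2CO3, DMF, 60 °C
Reagents that add atoms: benzyl bromide, BrCc1ccccc1
Why: Williamson O-benzylation of both phenols gives the hydrogenolysable ethers used throughout.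

Step 2
Reactants: 3 2-bromoprop-2-en-1-ol
Product: 4 2-bromoallyl benzyloxymethyl ether
Conditions: BnOCH2Cl, i-Pr2NEt, CH2Cl2, 0 °C to rt
Reagents that add atoms: benzyl chloromethyl ether, ClCOCc1ccccc1
Why: O-alkylation of the primary alcohol by the α-chloro ether gives a chelating acetal that is later removed by hydrogenolysis.

Step 3
Reactants: 2 1,2-bis(benzyloxy)-3-fluorobenzene; 4 2-bromoallyl benzyloxymethyl ether
Product: 6 1,2-bis(benzyloxy)-4-{3-[(benzyloxy)methoxy]prop-1-en-2-yl}-3-fluorobenzene, via arylzinc chloride 5 (not isolated)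
Conditions: n-BuLi, THF, −78 °C; ZnCl2; then 4, Pd(PPh3)4, THF, 50 °C
Reagents that add atoms: none
Why: Fluorine-directed ortho-lithiation (the C–H next to fluorine is the most acidic), transmetalation to zinc and Negishi coupling with the alkenyl bromide.

Step 4
Reactants: 6 1,2-bis(benzyloxy)-4-{3-[(benzyloxy)methoxy]prop-1-en-2-yl}-3-fluorobenzene; 7 3,4-bis(benzyloxy)benzaldehyde
Product: 10 (2R,3R)-7,8-bis(benzyloxy)-2-[3,4-bis(benzyloxy)phenyl]-3-[(benzyloxy)methoxy]-4-methylidenechromane (2,3-cis), via allylborane 8 (not isolated), via potassium alkoxide 9 (not isolated)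
Conditions: s-BuLi, THF, −78 °C; (−)-Ipc2BOMe; BF3·OEt2; 7, −78 °C; then MeOK, DMF, 60–80 °C
Reagents that add atoms: none
Why: Asymmetric γ-alkoxyallylboration followed in the same flask by intramolecular SNAr etherification, in which the chelated Z-oxyallyl unit gives the syn (2,3-cis) adduct through a chair transition state, the isopinocampheyl groups fix C2 as R, and the alkoxide closes the pyran ring on the ortho C–F.

Step 5
Reactants: 10 the 4-methylidenechromane
Product: 11 (2R,3S)-7,8-bis(benzyloxy)-2-[3,4-bis(benzyloxy)phenyl]-3-[(benzyloxy)methoxy]chroman-4-one (2,3-cis)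
Conditions: OsO4 (cat.), NaIO4, 2,6-lutidine, dioxane/H2O, rt
Reagents that add atoms: osmium tetroxide, O=[Os](=O)(=O)=O (oxygen donor, used catalytically and restored by sodium periodate, [Na+].[O-]I(=O)(=O)=O)
Why: Lemieux–Johnson cleavage of the 1,1-disubstituted alkene under buffered conditions that should leave the epimerisable cis C3 centre untouched.

Step 6
Reactants: 12 2-bromo-5-fluorophenol
Product: 13 3-bromo-6-fluoro-2-hydroxybenzaldehyde
Conditions: MgCl2, Et3N, (CH2O)n, MeCN, reflux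
Reagents that add atoms: paraformaldehyde (as formaldehyde), C=O
Why: Magnesium-mediated ortho-formylation of the phenol at its only free ortho position.

Step 7
Reactants: 13 3-bromo-6-fluoro-2-hydroxybenzaldehyde
Product: 14 3-bromo-6-fluorobenzene-1,2-diol
Conditions: H2O2, NaOH, THF/H2O, 0 °C to rt
Reagents that add atoms: hydrogen peroxide, OO
Why: Dakin oxidation of the ortho-hydroxybenzaldehyde (aryl migration, then hydrolysis of the formate) gives the catechol.

Step 8
Reactants: 14 3-bromo-6-fluorobenzene-1,2-diol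
Product: 15 2,3-bis(benzyloxy)-1-bromo-4-fluorobenzene
Conditions: BnBr, K2CO3, DMF, 60 °C
Reagents that add atoms: benzyl bromide, BrCc1ccccc1
Why: Williamson O-benzylation of both phenols.

Step 9
Reactants: 15 2,3-bis(benzyloxy)-1-bromo-4-fluorobenzene
Product: 17 2,3-bis(benzyloxy)-1-bromo-5-chloro-4-fluorobenzene, via aryllithium 16 (not isolated)
Conditions: LiN(i-Pr)2, THF, −78 °C; C2Cl6
Reagents that add atoms: hexachloroethane, ClC(Cl)(Cl)C(Cl)(Cl)Cl
Why: The amide base removes the proton ortho to fluorine (bromine is retained at −78 °C) and the aryllithium is chlorinated, which installs the later coupling handle at C4a of the lower ring A.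

Step 10
Reactants: 17 2,3-bis(benzyloxy)-1-bromo-5-chloro-4-fluorobenzene; 11 the 2,3-cis chroman-4-one
Product: 19 (2R)-2,3-cis-7,8-bis(benzyloxy)-2-[3,4-bis(benzyloxy)phenyl]-3-[(benzyloxy)methoxy]-4-[2,3-bis(benzyloxy)-5-chloro-4-fluorophenyl]chroman-4-ol (C4 drawn for aryl attack anti to the 3-alkoxy group), via aryllithium 18 (not isolated)
Conditions: n-BuLi, THF, −78 °C; then 11, −78 to −40 °C
Reagents that add atoms: none
Why: Bromine–lithium exchange (faster than attack at C–Cl) and 1,2-addition of the aryllithium to the chelating α-alkoxy ketone; the new C4 centre is erased in the next step, so its configuration is immaterial.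

Step 11
Reactants: 19 the tertiary chroman-4-ol
Product: 20 (2R)-2,3-cis-3,4-cis-7,8-bis(benzyloxy)-2-[3,4-bis(benzyloxy)phenyl]-3-[(benzyloxy)methoxy]-4-[2,3-bis(benzyloxy)-5-chloro-4-fluorophenyl]chromane
Conditions: Et3SiH (excess), CF3CO2H, CH2Cl2, −78 to −30 °C
Reagents that add atoms: none
Why: Ionic hydrogenation, in which the doubly benzylic C4 cation should take hydride on the face anti to the axial 3-alkoxy group and the 2-aryl group, so that the new aryl group ends cis to both (all-cis).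

Step 12
Reactants: 20 the all-cis aryl chloride; 4 2-bromoallyl benzyloxymethyl ether
Product: 22 (2R)-2,3-cis-3,4-cis-7,8-bis(benzyloxy)-2-[3,4-bis(benzyloxy)phenyl]-3-[(benzyloxy)methoxy]-4-(2,3-bis(benzyloxy)-5-{3-[(benzyloxy)methoxy]prop-1-en-2-yl}-4-fluorophenyl)chromane, via alkenylzinc chloride 21 (not isolated)
Conditions: 4, t-BuLi, Et2O, −78 °C; ZnCl2, THF; then 20, Pd2(dba)3, XPhos, THF, 60 °C
Reagents that add atoms: none
Why: Halogen–lithium exchange, transmetalation to zinc and Negishi coupling with the aryl chloride, for which a bulky biarylphosphine ligand is the established choice.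

Step 13
Reactants: 22 the 2-aryl allyl ether carrying the upper flavan; 7 3,4-bis(benzyloxy)benzaldehyde
Product: 25 the bis-flavan in which the upper all-cis unit is joined C4 to C6 of (2R,3R)-2,3-cis-7,8-bis(benzyloxy)-2-[3,4-bis(benzyloxy)phenyl]-3-[(benzyloxy)methoxy]-4-methylidenechromane, via allylborane 23 (not isolated), via potassium alkoxide 24 (not isolated)
Conditions: s-BuLi, THF, −78 °C; (−)-Ipc2BOMe; BF3·OEt2; 7, −78 °C; then MeOK, DMF, 60–80 °C
Reagents that add atoms: none
Why: s-BuLi removes an allylic O–CH2 proton of 22 with chelation by the acetal, boron is delivered to the CH2 terminus and, after BF3-induced loss of methoxide, allylborane 23 adds to 7 through a closed chair transition state to form C2–C3, and methoxide then releases alkoxide 24, which displaces fluoride at C8a by addition–elimination to form O1–C8a. The closest known reaction types are the diisopinocampheylborane γ-alkoxyallylboration of aldehydes and the alkoxide–aryl fluoride SNAr cyclisation used to close flavan pyran rings. The pyran ring closes in the 6-exo-trig mode at the aromatic carbon. C2 (R) is controlled by the isopinocampheyl groups on boron (reagent control of the aldehyde face) and C3 (R) by the Z-γ-alkoxy geometry, which places the alkoxy group axial in the chair and gives the syn, that is 2,3-cis, relationship. The step needs site-selective lithiation in the presence of benzylic and diarylmethine C–H bonds, which the chelating acetal, the allylic activation by the aryl-substituted alkene and −78 °C should secure, and reagent-over-substrate facial control, which the distance of the upper flavan from the aldehyde secures; the ring closure is favoured because fluoride sits ortho to the allyl-bearing carbon C4a.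

Step 14
Reactants: 25 the bis-flavan with the 4-methylidene group
Product: 26 the bis-flavan with the lower unit as the (2R,3S)-2,3-cis-3-[(benzyloxy)methoxy]chroman-4-one
Conditions: OsO4 (cat.), NaIO4, 2,6-lutidine, dioxane/H2O, rt
Reagents that add atoms: osmium tetroxide, O=[Os](=O)(=O)=O (oxygen donor, used catalytically and restored by sodium periodate, [Na+].[O-]I(=O)(=O)=O)
Why: Lemieux–Johnson cleavage of the only alkene in the molecule.

Step 15
Reactants: 26 the fully protected ketone
Product: 27 the free decahydroxy ketone (upper all-cis flavan-3-ol joined C4 to C6 of the 2,3-cis-3-hydroxychroman-4-one)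
Conditions: H2 (1 atm), Pd(OH)2/C, THF/MeOH, rt
Reagents that add atoms: none
Why: Hydrogenolysis should remove the eight benzyl ethers and both benzyloxymethyl acetals (the hemiformals lose formaldehyde) while leaving the aryl ketone, which avoids exposing a benzylic C4 alcohol to the catalyst.

Step 16
Reactants: 27 the free decahydroxy ketone
Product: 28 the target, (2R,3R,4R)-2,3-cis-3,4-cis-3′,4′,7,8-tetrahydroxyflavan-3-ol joined C4 to C6 of (2R,3R,4S)-2,3-cis-3,4-trans-3′,4′,7,8-tetrahydroxyflavan-3,4-diol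
Conditions: Me4NBH(OAc)3, MeCN/AcOH, −20 °C
Reagents that add atoms: none
Why: Hydroxyl-directed reduction, in which the axial 3-hydroxyl binds the acetoxyborohydride and delivers hydride to the same face of the C4 ketone, should give the 3,4-trans (4S) alcohol.

Compound list
1 | 3-fluorocatechol | Oc1cccc(F)c1O | starting material
2 | 1,2-bis(benzyloxy)-3-fluorobenzene | Fc1cccc(OCc2ccccc2)c1OCc1ccccc1 | intermediate
3 | 2-bromoprop-2-en-1-ol | OCC(Br)=C | starting material
4 | 2-bromoallyl benzyloxymethyl ether | C=C(Br)COCOCc1ccccc1 | intermediate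
5 | [3,4-bis(benzyloxy)-2-fluorophenyl]zinc chloride | Cl[Zn]c1ccc(OCc2ccccc2)c(OCc2ccccc2)c1F | intermediate
6 | 1,2-bis(benzyloxy)-4-{3-[(benzyloxy)methoxy]prop-1-en-2-yl}-3-fluorobenzene | C=C(COCOCc1ccccc1)c1ccc(OCc2ccccc2)c(OCc2ccccc2)c1F | intermediate
7 | 3,4-bis(benzyloxy)benzaldehyde | O=Cc1ccc(OCc2ccccc2)c(OCc2ccccc2)c1 | starting material
8 | {2-[3,4-bis(benzyloxy)-2-fluorophenyl]-3-[(benzyloxy)methoxy]prop-2-en-1-yl}diisopinocampheylborane, alkoxy group cis to the CH2–B carbon, Ipc groups from (+)-α-pinene | c1ccccc1COCO/C=C(\CB([C@@H]1C[C@@H]2C[C@@H](C2(C)C)[C@H]1C)[C@@H]1C[C@@H]2C[C@@H](C2(C)C)[C@H]1C)c1ccc(OCc2ccccc2)c(OCc2ccccc2)c1F | intermediate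
9 | potassium (1R,2R)-1-[3,4-bis(benzyloxy)phenyl]-3-[3,4-bis(benzyloxy)-2-fluorophenyl]-2-[(benzyloxy)methoxy]but-3-en-1-olate (syn) | [K+].[O-][C@H](c1ccc(OCc2ccccc2)c(OCc2ccccc2)c1)[C@H](OCOCc1ccccc1)C(=C)c1ccc(OCc2ccccc2)c(OCc2ccccc2)c1F | intermediate
10 | (2R,3R)-7,8-bis(benzyloxy)-2-[3,4-bis(benzyloxy)phenyl]-3-[(benzyloxy)methoxy]-4-methylidenechromane | C(c1ccccc1)Oc1ccc([C@H]2Oc3c(ccc(OCc4ccccc4)c3OCc3ccccc3)C(=C)[C@H]2OCOCc2ccccc2)cc1OCc1ccccc1 | intermediate
11 | (2R,3S)-7,8-bis(benzyloxy)-2-[3,4-bis(benzyloxy)phenyl]-3-[(benzyloxy)methoxy]chroman-4-one | C(c1ccccc1)Oc1ccc([C@H]2Oc3c(ccc(OCc4ccccc4)c3OCc3ccccc3)C(=O)[C@H]2OCOCc2ccccc2)cc1OCc1ccccc1 | intermediate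
12 | 2-bromo-5-fluorophenol | Oc1cc(F)ccc1Br | starting material
13 | 3-bromo-6-fluoro-2-hydroxybenzaldehyde | O=Cc1c(F)ccc(Br)c1O | intermediate
14 | 3-bromo-6-fluorobenzene-1,2-diol | Oc1c(F)ccc(Br)c1O | intermediate
15 | 2,3-bis(benzyloxy)-1-bromo-4-fluorobenzene | Fc1ccc(Br)c(OCc2ccccc2)c1OCc1ccccc1 | intermediate
16 | [3,4-bis(benzyloxy)-5-bromo-2-fluorophenyl]lithium | [Li]c1cc(Br)c(OCc2ccccc2)c(OCc2ccccc2)c1F | intermediate
17 | 2,3-bis(benzyloxy)-1-bromo-5-chloro-4-fluorobenzene | Clc1cc(Br)c(OCc2ccccc2)c(OCc2ccccc2)c1F | intermediate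
18 | [2,3-bis(benzyloxy)-5-chloro-4-fluorophenyl]lithium | [Li]c1cc(Cl)c(F)c(OCc2ccccc2)c1OCc1ccccc1 | intermediate
19 | (2R)-2,3-cis-4-aryl-chroman-4-ol from 11 and 18, aryl = 2,3-bis(benzyloxy)-5-chloro-4-fluorophenyl | C(c1ccccc1)Oc1ccc([C@H]2Oc3c(ccc(OCc4ccccc4)c3OCc3ccccc3)[C@](O)(c3cc(Cl)c(F)c(OCc4ccccc4)c3OCc3ccccc3)[C@H]2OCOCc2ccccc2)cc1OCc1ccccc1 | intermediate
20 | (2R)-2,3-cis-3,4-cis-4-[2,3-bis(benzyloxy)-5-chloro-4-fluorophenyl]-7,8-bis(benzyloxy)-2-[3,4-bis(benzyloxy)phenyl]-3-[(benzyloxy)methoxy]chromane | C(c1ccccc1)Oc1ccc([C@H]2Oc3c(ccc(OCc4ccccc4)c3OCc3ccccc3)[C@@H](c3cc(Cl)c(F)c(OCc4ccccc4)c3OCc3ccccc3)[C@H]2OCOCc2ccccc2)cc1OCc1ccccc1 | intermediate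
21 | {3-[(benzyloxy)methoxy]prop-1-en-2-yl}zinc chloride | C=C([Zn]Cl)COCOCc1ccccc1 | intermediate
22 | all-cis flavan 20 with the chlorine replaced by the 3-[(benzyloxy)methoxy]prop-1-en-2-yl group | C(c1ccccc1)Oc1ccc([C@H]2Oc3c(ccc(OCc4ccccc4)c3OCc3ccccc3)[C@@H](c3cc(C(=C)COCOCc4ccccc4)c(F)c(OCc4ccccc4)c3OCc3ccccc3)[C@H]2OCOCc2ccccc2)cc1OCc1ccccc1 | intermediate
23 | diisopinocampheyl allylborane from 22, alkoxy group cis to the CH2–B carbon | C(c1ccccc1)Oc1ccc([C@H]2Oc3c(ccc(OCc4ccccc4)c3OCc3ccccc3)[C@@H](c3cc(/C(CB([C@@H]4C[C@@H]5C[C@@H](C5(C)C)[C@H]4C)[C@@H]4C[C@@H]5C[C@@H](C5(C)C)[C@H]4C)=C/OCOCc4ccccc4)c(F)c(OCc4ccccc4)c3OCc3ccccc3)[C@H]2OCOCc2ccccc2)cc1OCc1ccccc1 | intermediate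
24 | potassium alkoxide of the (1R,2R)-syn homoallylic alcohol from 23 and 7 | [K+].C(c1ccccc1)Oc1ccc([C@H]2Oc3c(ccc(OCc4ccccc4)c3OCc3ccccc3)[C@@H](c3cc(C(=C)[C@@H](OCOCc4ccccc4)[C@H]([O-])c4ccc(OCc5ccccc5)c(OCc5ccccc5)c4)c(F)c(OCc4ccccc4)c3OCc3ccccc3)[C@H]2OCOCc2ccccc2)cc1OCc1ccccc1 | intermediate
25 | protected bis-flavan, lower unit (2R,3R)-2,3-cis-4-methylidenechromane | C(c1ccccc1)Oc1ccc([C@H]2Oc3c(ccc(OCc4ccccc4)c3OCc3ccccc3)[C@@H](c3cc4c(c(OCc5ccccc5)c3OCc3ccccc3)O[C@H](c3ccc(OCc5ccccc5)c(OCc5ccccc5)c3)[C@H](OCOCc3ccccc3)C4=C)[C@H]2OCOCc2ccccc2)cc1OCc1ccccc1 | intermediate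
26 | protected bis-flavan, lower unit (2R,3S)-2,3-cis-chroman-4-one | C(c1ccccc1)Oc1ccc([C@H]2Oc3c(ccc(OCc4ccccc4)c3OCc3ccccc3)[C@@H](c3cc4c(c(OCc5ccccc5)c3OCc3ccccc3)O[C@H](c3ccc(OCc5ccccc5)c(OCc5ccccc5)c3)[C@H](OCOCc3ccccc3)C4=O)[C@H]2OCOCc2ccccc2)cc1OCc1ccccc1 | intermediate
27 | free decahydroxy ketone | Oc1ccc([C@H]2Oc3c(ccc(O)c3O)[C@@H](c3cc4c(c(O)c3O)O[C@H](c3ccc(O)c(O)c3)[C@H](O)C4=O)[C@H]2O)cc1O | intermediate
28 | target (CNP0143773.1) | Oc1ccc([C@H]2Oc3c(ccc(O)c3O)[C@@H](c3cc4c(c(O)c3O)O[C@H](c3ccc(O)c(O)c3)[C@H](O)[C@H]4O)[C@H]2O)cc1O | target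

Total step count: 16. Longest linear sequence: 11 steps (12 → 13 → 14 → 15 → 17 → 19 → 20 → 22 → 25 → 26 → 27 → 28; the branch from 1 through 2, 6, 10 and 11 is equally long).

Steps most likely to fail

Step 13. The lithiation may lose site selectivity, with deprotonation at the diarylmethine or benzylic C–H bonds. The boron-bound alkoxide may also cyclise slowly, so that base-induced migration of the exocyclic alkene competes. The fallback sets out from 22 and returns at 26. Lemieux–Johnson cleavage of the alkene in 22 (OsO4 cat., NaIO4, 2,6-lutidine) would give the α-[(benzyloxy)methoxy] aryl ketone F1. Soft enolisation with diisopinocampheylboron triflate of the matching hand and i-Pr2NEt (Z boron enolate), addition of 7 at −78 °C and oxidative work-up would give the syn aldol F2. Treatment of F2 with Cs2CO3 in DMF at 0 °C would displace the ortho fluoride, now activated by the ketone, and close the pyran ring to give 26.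

Step 11. The C4 cation may lose a proton to give the enol ether, may be captured by the neighbouring acetal oxygen, or may take hydride on the wrong face. The fallback sets out from 19 and returns at 20. Dehydration of 19 with Ph2S[OC(CF3)2Ph]2 in CH2Cl2 would give the 4-aryl-3-alkoxy-2H-chromene F3. Homogeneous hydrogenation of F3 with [Ir(cod)(PCy3)(py)]PF6 under H2 should add both hydrogens to the face opposite the C2 aryl group without cleaving benzyl ethers or the aryl chloride, and give all-cis 20.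

Step 16. Facial selectivity may be poor if the phenols compete for the borohydride and the hydroxyl direction is lost, and the cis C3 centre may epimerise before reduction. The fallback sets out from 27 and returns at 28. NaBH4 in MeOH at 0 °C would be expected to attack anti to the axial 3-hydroxyl and give the 3,4-cis epimer F4. Brief warming of F4 in dilute aqueous acetic acid would ionise the benzylic C4 hydroxyl, and capture of the cation by water anti to the 3-hydroxyl would give the 3,4-trans alcohol 28.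

Further compounds
F1 | step 13 | aryl ketone from cleavage of 22, lower ring A bearing C(=O)CH2O-CH2OBn ortho to fluorine | C(c1ccccc1)Oc1ccc([C@H]2Oc3c(ccc(OCc4ccccc4)c3OCc3ccccc3)[C@@H](c3cc(C(=O)COCOCc4ccccc4)c(F)c(OCc4ccccc4)c3OCc3ccccc3)[C@H]2OCOCc2ccccc2)cc1OCc1ccccc1
F2 | step 13 | syn aldol of F1 with 7 (2,3-syn α-alkoxy-β-hydroxy ketone) | C(c1ccccc1)Oc1ccc([C@H]2Oc3c(ccc(OCc4ccccc4)c3OCc3ccccc3)[C@@H](c3cc(C(=O)[C@@H](OCOCc4ccccc4)[C@H](O)c4ccc(OCc5ccccc5)c(OCc5ccccc5)c4)c(F)c(OCc4ccccc4)c3OCc3ccccc3)[C@H]2OCOCc2ccccc2)cc1OCc1ccccc1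
F3 | step 11 | (2R)-4-aryl-3-[(benzyloxy)methoxy]-2H-chromene from dehydration of 19 | C(c1ccccc1)Oc1ccc([C@H]2Oc3c(ccc(OCc4ccccc4)c3OCc3ccccc3)C(c3cc(Cl)c(F)c(OCc4ccccc4)c3OCc3ccccc3)=C2OCOCc2ccccc2)cc1OCc1ccccc1
F4 | step 16 | 4-epimer of the target, lower unit 2,3-cis-3,4-cis | Oc1ccc([C@H]2Oc3c(ccc(O)c3O)[C@@H](c3cc4c(c(O)c3O)O[C@H](c3ccc(O)c(O)c3)[C@H](O)[C@@H]4O)[C@H]2O)cc1O
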